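**Plan**
- Retrosynthetic cuts, in order: the C1'–C2' bond of the ethylene link (Wittig, then diimide); the C1–C2 bond of ring B (cation–olefin closure); the C4a–C8a and C7–C8 bonds of ring A (Diels–Alder). In the peroxide half: O2–C3 (hydroperoxide SN2), O1–C6 (epoxide perhydrolysis) and Cα–C3 (aldol).
- Forward: ring A is made first from a geranyl-acetate-derived triene, then ring B is closed. The 1,2-dioxane is built separately and closed at O2–C3. The halves are joined last and the carboxyl is freed at the end.
- Feature used: ring B is an ionone-type ring whose gem-dimethyl carbon C1 is bonded to C2 of the tetrasubstituted C2=C3 alkene. C1 together with ring A (C8a, 1,4 to the methyl-bearing C6 of the C5=C6 alkene) is an α-terpinyl unit. A C1 cation on a preformed cis-cyclohexene can therefore be captured by a C2=C3 alkene hanging from C4a.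
- Stereochemistry: C4a/C8a come from an auxiliary-controlled endo Diels–Alder reaction. C6 comes from a Sharpless epoxidation and is inverted once by H2O2. C3 and Cα come from an Evans syn-aldol, with C3 inverted once on ring closure.

Key step: step 8

Remark: the bicycle carries naphthalene numbering, C1'/C2' are the link carbons (C1' on C2), the dioxane is O1–O2–C3–C4–C5–C6 (C6 quaternary) and Cα is the propanoate C2. The position of the new ring-B alkene after step 8 is not relied on, because step 9 converges the isomers. Compound 35 is drawn E, but either geometry gives 36.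

**Step 1**
Reactants: 1 geranyl acetate
Product: 2 (2E)-6-chloro-3,7-dimethylocta-2,7-dienyl acetate
Conditions: t-BuOCl, SiO2, hexane, 0 °C
Reagents that add atoms: tert-butyl hypochlorite, CC(C)(C)OCl
Why: Ene-type allylic chlorination, in which electrophilic chlorine attacks the electron-richer 6,7-alkene (the 2,3-alkene is deactivated by the allylic acetate) and the double bond moves to the terminus; the racemic C6 centre disappears in step 2.

**Step 2**
Reactants: 2 chloro acetate
Product: 3 (2E,5E)-3,7-dimethylocta-2,5,7-trienyl acetate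
Conditions: Li2CO3, LiBr (cat.), DMF, 100 °C
Reagents that add atoms: none
Why: Base-mediated dehydrochlorination of the secondary allylic chloride toward the only conjugated diene, a pair of operations known for the same prenyl terminus of linalyl acetate; the E geometry at C5=C6 is the thermodynamic one.

**Step 3**
Reactants: 4 (R)-4-benzyloxazolidin-2-one; 5 acryloyl chloride
Product: 6 (R)-3-acryloyl-4-benzyloxazolidin-2-one
Conditions: n-BuLi, THF, −78 °C; then 5, −78 → 0 °C
Reagents that add atoms: none
Why: N-Acylation of the lithiated oxazolidinone by the acid chloride (Evans imide formation).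

**Step 4**
Reactants: 3 trienyl acetate; 6 acrylimide
Product: 7 Diels–Alder imide (1S,2R)
Conditions: Et2AlCl (1.4 equiv), CH2Cl2, −78 °C
Reagents that add atoms: none
Why: Evans auxiliary-controlled Diels–Alder reaction, in which the aluminium-chelated s-cis acrylimide is attacked endo on the face opposite the benzyl group: the 1-alkyl and 3-methyl groups of the diene both direct the carbonyl-bearing carbon next to the side chain, the E diene plus endo approach give the cis 1,2-relationship, and the (R)-auxiliary sets C1 as S and hence C2 as R.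

**Step 5**
Reactants: 7 Diels–Alder imide
Product: 9 hydroxy benzyl ester, via benzyl ester acetate 8 (not isolated)
Conditions: LiOBn (3 equiv, from BnOH and n-BuLi), THF, 0 °C
Reagents that add atoms: lithium benzyloxide, [Li+].[O-]Cc1ccccc1
Why: Alkoxide transesterification, in which benzyloxide attacks the exocyclic imide carbonyl (auxiliary released) and also exchanges the acetate, at a temperature where C1–H is not enolized, so the cis relationship is kept.

**Step 6**
Reactants: 9 hydroxy benzyl ester
Product: 11 diol, via methyl ketone 10 (not isolated)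
Conditions: MeMgBr (5 equiv), Et2O/THF, 0 °C → rt
Reagents that add atoms: methylmagnesium bromide, C[Mg]Br
Why: Double Grignard addition to the ester through the methyl ketone (the classical α-terpineol construction); carbonyl addition is faster than enolization, so C1 keeps its configuration.

**Step 7**
Reactants: 11 diol
Product: 12 carbinol pivalate
Conditions: PivCl, pyridine, CH2Cl2, 0 °C
Reagents that add atoms: pivaloyl chloride, CC(C)(C)C(Cl)=O
Why: Chemoselective acylation, in which the primary allylic hydroxyl reacts and the tertiary one does not; the pivalate also deactivates the allylic C–O bond for step 8.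

**Step 8**
Reactants: 12 carbinol pivalate
Product: 13 [(4aR,8aS)-1,1,3,6-tetramethyl-1,4,4a,7,8,8a-hexahydronaphthalen-2-yl]methyl pivalate
Conditions: SnCl4 (1.5 equiv), 2,6-di-tert-butyl-4-methylpyridine (2 equiv), CH2Cl2, −78 → −40 °C
Reagents that add atoms: none
Why: SnCl4 ionizes the tertiary carbinol to an α-terpinyl-type cation on the carbon attached to C8a, the cis side-chain alkene attacks it through its CH terminus (the future C2) to give the tertiary C3 cation, and this loses a proton while the hindered pyridine takes up the HCl so that no free acid reaches the ring-A alkene. The closest known reaction type is the acid-induced cation–olefin cyclization of geranyl and farnesyl esters to cyclogeranyl and drimenyl esters, here started from a carbinol instead of an alkene. Ring B closes in the 6-endo-trig mode through a chair-like transition state, and the one bond formed joins the fully substituted C1 to C2. No stereocentre is created: C4a and C8a are already cis in 12 and are not touched, C1 carries two methyl groups and C2 ends sp2. The step needs chemoselectivity (ionization at the carbinol and not at the allylic ester, capture by the side-chain alkene before elimination or hydride shift), which the substrate secures by the cis 1,2-arrangement that holds the alkene in reach for a six-membered ring, by the 3-methyl group that polarizes the alkene for Markovnikov attack, and by the pivalate. The regiochemistry of proton loss is not secured by the substrate, so the Δ3 and exocyclic isomers expected beside 13 are carried into step 9, where all converge.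

**Step 9**
Reactants: 13 bicyclic pivalate
Product: 15 bicyclic enal, via bicyclic alcohol 14 (not isolated)
Conditions: LiAlH4, Et2O, 0 °C; crude: Dess–Martin periodinane, CH2Cl2, rt; then DBU (0.2 equiv), rt
Reagents that add atoms: none
Why: Hydride cleavage of the pivalate, Dess–Martin oxidation and amidine-mediated conjugation (the α- to β-cyclocitral isomerization): each positional alkene isomer gives an aldehyde whose acidic α- or γ-hydrogen lets the double bond move to the conjugated tetrasubstituted C2=C3 position, while the ring-A alkene and C4a/C8a carry no acidic hydrogen.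

**Step 10**
Reactants: 15 bicyclic enal
Product: 14 bicyclic alcohol
Conditions: NaBH4, MeOH, 0 °C
Reagents that add atoms: none
Why: 1,2-Reduction of the hindered conjugated aldehyde by borohydride (β-cyclocitral to β-cyclogeraniol type), which returns 14 as a single alkene isomer.

**Step 11**
Reactants: 14 bicyclic alcohol
Product: 16 bicyclic phosphonium bromide
Conditions: PPh3·HBr, CH2Cl2/MeOH, rt
Reagents that add atoms: triphenylphosphine hydrobromide, Br.P(c1ccccc1)(c1ccccc1)c1ccccc1
Why: Ionization of the allylic alcohol by the phosphonium acid and capture of the allyl cation by PPh3 at its primary terminus (the β-cyclogeranyl phosphonium salt preparation); the weak acid should leave the ring-A alkene alone.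

**Step 12**
Reactants: 17 2-methylprop-2-en-1-ol
Product: 19 (R)-2-methylglycidyl tosylate, via (S)-2-methylglycidol 18 (not isolated)
Conditions: Ti(OiPr)4 (5 mol%), L-(+)-DIPT (6 mol%), t-BuOOH, 4 Å MS, CH2Cl2, −20 °C; then TsCl, Et3N, DMAP (cat.), −10 °C
Reagents that add atoms: tert-butyl hydroperoxide, CC(C)(C)OO; 4-toluenesulfonyl chloride, Cc1ccc(cc1)S(Cl)(=O)=O
Why: Sharpless asymmetric epoxidation (L-(+)-tartrate delivers oxygen to the face that gives the S epoxy alcohol) followed by sulfonylation in the same flask; this sets the oxygenated quaternary carbon that becomes C6.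

**Step 13**
Reactants: 19 (R)-2-methylglycidyl tosylate
Product: 21 (R)-2-(but-3-enyl)-2-methyloxirane, via hydroxy tosylate 20 (not isolated)
Conditions: allylMgBr, CuI (10 mol%), THF, −40 °C; aq. NH4Cl; crude: K2CO3, MeOH, rt
Reagents that add atoms: allylmagnesium bromide, C=CC[Mg]Br
Why: Copper-catalysed Grignard opening of the epoxide at its CH2 terminus, then Williamson closure of the tertiary alkoxide onto the tosylate carbon; the C–O bond at the quaternary carbon is never broken, so its configuration is retained.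

**Step 14**
Reactants: 21 butenyl epoxide
Product: 23 3-[(2R)-2-methyloxiran-2-yl]propanal, via ozonide 22 (not isolated)
Conditions: O3, CH2Cl2, −78 °C; then PPh3, −78 °C → rt
Reagents that add atoms: ozone, [O-][O+]=O
Why: Ozonolysis of the terminal alkene with reductive work-up; the epoxide is inert to ozone and to PPh3 in the cold.

**Step 15**
Reactants: 23 epoxy aldehyde; 24 (R)-4-benzyl-3-propanoyloxazolidin-2-one
Product: 27 syn-aldol imide (2R,3S), via boron enolate 25 (not isolated), via boron aldolate 26 (not isolated)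
Conditions: 24, Bu2BOTf, iPr2NEt, CH2Cl2, 0 °C; then 23, −78 → 0 °C; pH 7 buffer, MeOH, 30% H2O2, 0 °C
Reagents that add atoms: none
Why: Evans syn-aldol reaction, in which the Z-boron enolate reacts through a Zimmerman–Traxler chair on the face opposite the benzyl group, so the (R)-auxiliary gives the 2R,3S syn adduct and thereby sets Cα and the C3 carbinol.

**Step 16**
Reactants: 27 syn-aldol imide
Product: 28 epoxy 1,3-diol
Conditions: LiBH4, MeOH (1 equiv), THF, 0 °C
Reagents that add atoms: none
Why: Reductive cleavage of the imide by LiBH4 to the primary alcohol (auxiliary recovered); the carboxyl is carried at the alcohol level so that the later C3 leaving group is not β to a carbonyl.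

**Step 17**
Reactants: 28 epoxy 1,3-diol
Product: 29 primary TBDPS ether
Conditions: TBDPSCl, imidazole, CH2Cl2, 0 °C
Reagents that add atoms: tert-butyl(chloro)diphenylsilane, CC(C)(C)[Si](Cl)(c1ccccc1)c1ccccc1
Why: Silylation, in which the bulky chlorosilane reacts at the primary hydroxyl only; TBDPS is chosen because it tolerates the acidic step 19.

**Step 18**
Reactants: 29 primary TBDPS ether
Product: 30 epoxy mesylate
Conditions: MsCl, Et3N, CH2Cl2, 0 °C
Reagents that add atoms: methanesulfonyl chloride, CS(Cl)(=O)=O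
Why: Sulfonylation of the secondary alcohol with retention at C3, which makes C3 the electrophile for the peroxide ring closure.

**Step 19**
Reactants: 30 epoxy mesylate
Product: 31 tertiary hydroperoxide
Conditions: H2O2 (anhydrous, in Et2O), phosphomolybdic acid (cat.), Et2O, rt
Reagents that add atoms: hydrogen peroxide, OO
Why: Acid-catalysed perhydrolysis of the epoxide, in which H2O2 opens the 2,2-disubstituted epoxide at the tertiary carbon in a borderline SN2 process with inversion; this gives the C6 hydroperoxide in the configuration of the target and frees the CH2OH handle.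

**Step 20**
Reactants: 31 tertiary hydroperoxide
Product: 32 dioxane alcohol
Conditions: KOt-Bu (1.05 equiv), 18-crown-6, THF, 0 °C
Reagents that add atoms: none
Why: Intramolecular O-alkylation of the hydroperoxide (6-exo-tet SN2), in which the peroxy anion, formed selectively because OOH is far more acidic than the alcohol, displaces the mesylate with inversion and sets C3 as R.

**Step 21**
Reactants: 32 dioxane alcohol
Product: 33 dioxane aldehyde
Conditions: Dess–Martin periodinane, CH2Cl2, 0 °C → rt
Reagents that add atoms: none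
Why: Dess–Martin oxidation of the neopentyl-type primary alcohol to an aldehyde that cannot enolize; dialkyl peroxides tolerate the reagent.

**Step 22**
Reactants: 16 bicyclic phosphonium bromide; 33 dioxane aldehyde
Product: 35 diene silyl ether, via phosphorus ylide 34 (not isolated)
Conditions: NaHMDS, THF, −78 °C; then 33, −78 → 0 °C
Reagents that add atoms: none
Why: Wittig olefination, in which the allylic ylide adds to the non-enolizable aldehyde at a temperature where the dialkyl peroxide should not be attacked; the C1'=C2' geometry is irrelevant because the bond is saturated next.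

**Step 23**
Reactants: 35 diene silyl ether
Product: 36 saturated silyl ether
Conditions: potassium azodicarboxylate, AcOH, MeOH/CH2Cl2, 0 °C → rt
Reagents that add atoms: none
Why: Diimide reduction, a concerted syn transfer of H2 that does not touch the O–O bond and is faster for the 1,2-disubstituted alkene than for the trisubstituted ring-A and tetrasubstituted ring-B alkenes.

**Step 24**
Reactants: 36 saturated silyl ether
Product: 37 primary alcohol
Conditions: TBAF, AcOH, THF, rt
Reagents that add atoms: none
Why: Fluoride desilylation, buffered with acetic acid so that the peroxide does not meet a strong base.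

**Step 25**
Reactants: 37 primary alcohol
Product: 39 target acid, via aldehyde 38 (not isolated)
Conditions: TEMPO (cat.), PhI(OAc)2 (2.2 equiv), MeCN/H2O, rt
Reagents that add atoms: water, O
Why: Oxoammonium (TEMPO) oxidation with PhI(OAc)2 in wet acetonitrile (alcohol to aldehyde to hydrate to acid) under near-neutral conditions that should spare the peroxide, both alkenes and the Cα centre.

**Compound list**
1 | geranyl acetate, (2E)-3,7-dimethylocta-2,6-dien-1-yl acetate | CC(C)=CCC/C(C)=C/COC(C)=O | starting material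
2 | (2E)-6-chloro-3,7-dimethylocta-2,7-dien-1-yl acetate (racemic at C6) | CC(=C)C(Cl)CC/C(C)=C/COC(C)=O | intermediate
3 | (2E,5E)-3,7-dimethylocta-2,5,7-trien-1-yl acetate | CC(=C)/C=C/C/C(C)=C/COC(C)=O | intermediate
4 | (4R)-4-benzyl-1,3-oxazolidin-2-one | O=C1N[C@H](Cc2ccccc2)CO1 | starting material
5 | acryloyl chloride | C=CC(Cl)=O | starting material
6 | (4R)-3-acryloyl-4-benzyl-1,3-oxazolidin-2-one | C=CC(=O)N1[C@H](Cc2ccccc2)COC1=O | intermediate
7 | (4R)-3-{[(1S,2R)-2-[(2E)-4-acetoxy-2-methylbut-2-en-1-yl]-4-methylcyclohex-3-en-1-yl]carbonyl}-4-benzyl-1,3-oxazolidin-2-one | CC1=C[C@@H](C/C(C)=C/COC(C)=O)[C@@H](C(=O)N2[C@H](Cc3ccccc3)COC2=O)CC1 | intermediate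
8 | benzyl (1S,2R)-2-[(2E)-4-acetoxy-2-methylbut-2-en-1-yl]-4-methylcyclohex-3-ene-1-carboxylate | CC1=C[C@@H](C/C(C)=C/COC(C)=O)[C@@H](C(=O)OCc2ccccc2)CC1 | intermediate
9 | benzyl (1S,2R)-2-[(2E)-4-hydroxy-2-methylbut-2-en-1-yl]-4-methylcyclohex-3-ene-1-carboxylate | CC1=C[C@@H](C/C(C)=C/CO)[C@@H](C(=O)OCc2ccccc2)CC1 | intermediate
10 | 1-{(1S,2R)-2-[(2E)-4-hydroxy-2-methylbut-2-en-1-yl]-4-methylcyclohex-3-en-1-yl}ethan-1-one | CC1=C[C@@H](C/C(C)=C/CO)[C@@H](C(C)=O)CC1 | intermediate
11 | 2-{(1S,2R)-2-[(2E)-4-hydroxy-2-methylbut-2-en-1-yl]-4-methylcyclohex-3-en-1-yl}propan-2-ol | CC1=C[C@@H](C/C(C)=C/CO)[C@@H](C(C)(C)O)CC1 | intermediate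
12 | (2E)-4-[(1R,6S)-6-(2-hydroxypropan-2-yl)-3-methylcyclohex-2-en-1-yl]-3-methylbut-2-en-1-yl 2,2-dimethylpropanoate | CC1=C[C@@H](C/C(C)=C/COC(=O)C(C)(C)C)[C@@H](C(C)(C)O)CC1 | intermediate
13 | [(4aR,8aS)-1,1,3,6-tetramethyl-1,4,4a,7,8,8a-hexahydronaphthalen-2-yl]methyl 2,2-dimethylpropanoate | CC1=C[C@H]2CC(C)=C(COC(=O)C(C)(C)C)C(C)(C)[C@H]2CC1 | intermediate
14 | [(4aR,8aS)-1,1,3,6-tetramethyl-1,4,4a,7,8,8a-hexahydronaphthalen-2-yl]methanol | CC1=C[C@H]2CC(C)=C(CO)C(C)(C)[C@H]2CC1 | intermediate
15 | (4aR,8aS)-1,1,3,6-tetramethyl-1,4,4a,7,8,8a-hexahydronaphthalene-2-carbaldehyde | CC1=C[C@H]2CC(C)=C(C=O)C(C)(C)[C@H]2CC1 | intermediate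
16 | {[(4aR,8aS)-1,1,3,6-tetramethyl-1,4,4a,7,8,8a-hexahydronaphthalen-2-yl]methyl}(triphenyl)phosphonium bromide | CC1=C[C@H]2CC(C)=C(C[P+](c3ccccc3)(c3ccccc3)c3ccccc3)C(C)(C)[C@H]2CC1.[Br-] | intermediate
17 | 2-methylprop-2-en-1-ol | CC(=C)CO | starting material
18 | [(2S)-2-methyloxiran-2-yl]methanol | C[C@]1(CO)CO1 | intermediate
19 | [(2R)-2-methyloxiran-2-yl]methyl 4-methylbenzenesulfonate | C[C@]1(COS(=O)(=O)c2ccc(C)cc2)CO1 | intermediate
20 | (2R)-2-hydroxy-2-methylhex-5-en-1-yl 4-methylbenzenesulfonate | C[C@](O)(COS(=O)(=O)c1ccc(C)cc1)CCC=C | intermediate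
21 | (2R)-2-(but-3-en-1-yl)-2-methyloxirane | C[C@@]1(CCC=C)CO1 | intermediate
22 | (2R)-2-methyl-2-[2-(1,2,4-trioxolan-3-yl)ethyl]oxirane (ozonide carbon unassigned) | C[C@@]1(CCC2OCOO2)CO1 | intermediate
23 | 3-[(2R)-2-methyloxiran-2-yl]propanal | C[C@@]1(CCC=O)CO1 | intermediate
24 | (4R)-4-benzyl-3-propanoyl-1,3-oxazolidin-2-one | CCC(=O)N1[C@H](Cc2ccccc2)COC1=O | starting material
25 | (4R)-4-benzyl-3-[(1Z)-1-(dibutylboranyloxy)prop-1-en-1-yl]-1,3-oxazolidin-2-one | C/C=C(\OB(CCCC)CCCC)N1[C@H](Cc2ccccc2)COC1=O | intermediate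
26 | dibutylborinate of 27 at the C3 oxygen | C[C@H]([C@@H](OB(CCCC)CCCC)CC[C@]1(C)CO1)C(=O)N1[C@H](Cc2ccccc2)COC1=O | intermediate
27 | (4R)-4-benzyl-3-{(2R,3S)-3-hydroxy-2-methyl-5-[(2R)-2-methyloxiran-2-yl]pentanoyl}-1,3-oxazolidin-2-one | C[C@H]([C@@H](O)CC[C@]1(C)CO1)C(=O)N1[C@H](Cc2ccccc2)COC1=O | intermediate
28 | (2S,3S)-2-methyl-5-[(2R)-2-methyloxiran-2-yl]pentane-1,3-diol | C[C@H]([C@@H](O)CC[C@]1(C)CO1)CO | intermediate
29 | (2S,3S)-1-{[tert-butyl(diphenyl)silyl]oxy}-2-methyl-5-[(2R)-2-methyloxiran-2-yl]pentan-3-ol | C[C@H]([C@@H](O)CC[C@]1(C)CO1)CO[Si](c1ccccc1)(c1ccccc1)C(C)(C)C | intermediate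
30 | (2S,3S)-1-{[tert-butyl(diphenyl)silyl]oxy}-2-methyl-5-[(2R)-2-methyloxiran-2-yl]pentan-3-yl methanesulfonate | C[C@H]([C@@H](OS(C)(=O)=O)CC[C@]1(C)CO1)CO[Si](c1ccccc1)(c1ccccc1)C(C)(C)C | intermediate
31 | (2S,3S,6S)-1-{[tert-butyl(diphenyl)silyl]oxy}-6-hydroperoxy-7-hydroxy-2,6-dimethylheptan-3-yl methanesulfonate | C[C@H]([C@@H](OS(C)(=O)=O)CC[C@@](OO)(C)CO)CO[Si](c1ccccc1)(c1ccccc1)C(C)(C)C | intermediate
32 | {(3R,6S)-3-[(2S)-1-{[tert-butyl(diphenyl)silyl]oxy}propan-2-yl]-6-methyl-1,2-dioxan-6-yl}methanol (target numbering of the dioxane) | C[C@H]([C@H]1CC[C@@](C)(CO)OO1)CO[Si](c1ccccc1)(c1ccccc1)C(C)(C)C | intermediate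
33 | (3R,6S)-3-[(2S)-1-{[tert-butyl(diphenyl)silyl]oxy}propan-2-yl]-6-methyl-1,2-dioxane-6-carbaldehyde (target numbering) | C[C@H]([C@H]1CC[C@@](C)(C=O)OO1)CO[Si](c1ccccc1)(c1ccccc1)C(C)(C)C | intermediate
34 | {[(4aR,8aS)-1,1,3,6-tetramethyl-1,4,4a,7,8,8a-hexahydronaphthalen-2-yl]methylidene}(triphenyl)phosphorane | CC1=C[C@H]2CC(C)=C(C=P(c3ccccc3)(c3ccccc3)c3ccccc3)C(C)(C)[C@H]2CC1 | intermediate
35 | tert-butyl{(2S)-2-[(3R,6S)-6-methyl-6-{(E)-2-[(4aR,8aS)-1,1,3,6-tetramethyl-1,4,4a,7,8,8a-hexahydronaphthalen-2-yl]ethenyl}-1,2-dioxan-3-yl]propoxy}diphenylsilane | CC1=C[C@H]2CC(C)=C(/C=C/[C@]3(C)CC[C@H]([C@@H](C)CO[Si](c4ccccc4)(c4ccccc4)C(C)(C)C)OO3)C(C)(C)[C@H]2CC1 | intermediate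
36 | tert-butyl{(2S)-2-[(3R,6R)-6-methyl-6-{2-[(4aR,8aS)-1,1,3,6-tetramethyl-1,4,4a,7,8,8a-hexahydronaphthalen-2-yl]ethyl}-1,2-dioxan-3-yl]propoxy}diphenylsilane | CC1=C[C@H]2CC(C)=C(CC[C@]3(C)CC[C@H]([C@@H](C)CO[Si](c4ccccc4)(c4ccccc4)C(C)(C)C)OO3)C(C)(C)[C@H]2CC1 | intermediate
37 | (2S)-2-[(3R,6R)-6-methyl-6-{2-[(4aR,8aS)-1,1,3,6-tetramethyl-1,4,4a,7,8,8a-hexahydronaphthalen-2-yl]ethyl}-1,2-dioxan-3-yl]propan-1-ol | CC1=C[C@H]2CC(C)=C(CC[C@]3(C)CC[C@H]([C@@H](C)CO)OO3)C(C)(C)[C@H]2CC1 | intermediate
38 | (2R)-2-[(3R,6R)-6-methyl-6-{2-[(4aR,8aS)-1,1,3,6-tetramethyl-1,4,4a,7,8,8a-hexahydronaphthalen-2-yl]ethyl}-1,2-dioxan-3-yl]propanal | CC1=C[C@H]2CC(C)=C(CC[C@]3(C)CC[C@H]([C@@H](C)C=O)OO3)C(C)(C)[C@H]2CC1 | intermediate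
39 | (2R)-2-[(3R,6R)-6-methyl-6-{2-[(4aR,8aS)-1,1,3,6-tetramethyl-1,4,4a,7,8,8a-hexahydronaphthalen-2-yl]ethyl}-1,2-dioxan-3-yl]propanoic acid | CC1=C[C@H]2CC(C)=C(CC[C@]3(C)CC[C@H]([C@@H](C)C(=O)O)OO3)C(C)(C)[C@H]2CC1 | target

**Totals**
Total step count: 25. Longest linear sequence: 14 steps (steps 1, 2, 4–11, 22–25 from geranyl acetate; equally steps 12–25 from 2-methylprop-2-en-1-ol).

**Steps most likely to fail**

Step 8 (ring-B closure). The tertiary cation may lose a proton or take a 1,2-hydride shift from C8a, which would scramble the ring fusion, before the ester-deactivated alkene captures it. Acid formed in the flask may also reach the ring-A alkene. The fallback sets out from 12 and changes the initiating event. Dehydration with Burgess reagent should give the isopropenyl triene (2E)-3-methyl-4-[(1R,6S)-3-methyl-6-(prop-1-en-2-yl)cyclohex-2-en-1-yl]but-2-en-1-yl pivalate F1. Mercury(II) triflate–N,N-dimethylaniline in nitromethane at −20 °C is expected to select the 1,1-disubstituted alkene over both trisubstituted ones, and the mercurinium ion is opened by the same side-chain alkene through the same C1–C2 bond. Brine then gives the organomercurial chloride {[(4aR,8aS)-1,3,6-trimethyl-2-(pivaloyloxymethyl)-1,4,4a,7,8,8a-hexahydronaphthalen-1-yl]methyl}mercury chloride F2 (C1 epimers). Reductive demercuration with NaBH4/NaOH turns CH2HgCl into the second C1 methyl group, and the route is rejoined at 13.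

Step 20 (peroxide ring closure). The base may cause elimination of the mesylate, O-alkylation by the neighbouring primary alkoxide to a tetrahydropyran, or fragmentation of the β-hydroxy hydroperoxide. The fallback sets out from 30 and reverses the order of the two C–O bond formations. Displacement of the mesylate by basic hydrogen peroxide (50% H2O2, KOH, MeOH, 0 °C) with inversion gives the secondary hydroperoxide tert-butyl{(2S,3R)-3-hydroperoxy-2-methyl-5-[(2R)-2-methyloxiran-2-yl]pentyloxy}diphenylsilane F3. Catalytic camphorsulfonic acid in CH2Cl2 should then open the epoxide at its tertiary carbon in the 6-exo mode with inversion. Both centres are inverted once, as in the main route, and the route is rejoined at 32.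

Step 22 (fragment union). The hindered allylic ylide may fail to add to the α-quaternary aldehyde, or the basic ylide may attack the peroxide. The fallback sets out from 14 and uses a Julia–Kocienski olefination. Mitsunobu reaction with 1-phenyl-1H-tetrazole-5-thiol (PPh3, DIAD) gives the sulfide 5-({[(4aR,8aS)-1,1,3,6-tetramethyl-1,4,4a,7,8,8a-hexahydronaphthalen-2-yl]methyl}sulfanyl)-1-phenyl-1H-tetrazole F4. Oxidation with ammonium molybdate/H2O2 gives the sulfone 5-({[(4aR,8aS)-1,1,3,6-tetramethyl-1,4,4a,7,8,8a-hexahydronaphthalen-2-yl]methyl}sulfonyl)-1-phenyl-1H-tetrazole F5. Its potassium salt (KHMDS, THF, −78 °C) is treated with 33, and the route is rejoined at 35.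

**Further compounds**
F1 | step 8 | (2E)-3-methyl-4-[(1R,6S)-3-methyl-6-(prop-1-en-2-yl)cyclohex-2-en-1-yl]but-2-en-1-yl 2,2-dimethylpropanoate | CC1=C[C@@H](C/C(C)=C/COC(=O)C(C)(C)C)[C@@H](C(C)=C)CC1
F2 | step 8 | {[(4aR,8aS)-1,3,6-trimethyl-2-(pivaloyloxymethyl)-1,4,4a,7,8,8a-hexahydronaphthalen-1-yl]methyl}mercury chloride (C1 epimers) | CC1=C[C@H]2CC(C)=C(COC(=O)C(C)(C)C)C(C)(C[Hg]Cl)[C@H]2CC1
F3 | step 20 | tert-butyl{(2S,3R)-3-hydroperoxy-2-methyl-5-[(2R)-2-methyloxiran-2-yl]pentyloxy}diphenylsilane | C[C@H]([C@H](OO)CC[C@]1(C)CO1)CO[Si](c1ccccc1)(c1ccccc1)C(C)(C)C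
F4 | step 22 | 5-({[(4aR,8aS)-1,1,3,6-tetramethyl-1,4,4a,7,8,8a-hexahydronaphthalen-2-yl]methyl}sulfanyl)-1-phenyl-1H-tetrazole | CC1=C[C@H]2CC(C)=C(CSc3nnnn3-c3ccccc3)C(C)(C)[C@H]2CC1
F5 | step 22 | 5-({[(4aR,8aS)-1,1,3,6-tetramethyl-1,4,4a,7,8,8a-hexahydronaphthalen-2-yl]methyl}sulfonyl)-1-phenyl-1H-tetrazole | CC1=C[C@H]2CC(C)=C(CS(=O)(=O)c3nnnn3-c3ccccc3)C(C)(C)[C@H]2CC1
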